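The route rests on cutting C8–C9 of the pentadecenyl chain (C1 = methyl end, C15 = benzylic carbon on the resorcinol ring). This is where the Z C7=C8 alkene of the allylic acetate unit C6–C7=C8 meets the unbranched C9–C15 tether. Both carbons enter as nucleophiles and are united oxidatively on boron. In a Zweifel olefination the arylheptyllithium adds to an E-alkenylboronate, iodine drives C9 from boron to C8, and anti elimination turns E into Z. One operation makes the bond, sets the cis geometry and frees the C6 hydroxyl. The precursor, a trans-vinylboronate, comes from syn hydroboration of silylated (R)-oct-1-yn-3-ol, which supplies the C6 stereocentre.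

Key step: step 6

Remark: the target is (6R,7Z)-15-(3,5-dihydroxyphenyl)pentadec-7-en-6-yl acetate, and this chain numbering is used throughout. Compounds 1, 3 and 7 are taken as commercial.

Step 1
Reactants: 1 5-bromobenzene-1,3-diol (5-bromoresorcinol)
Product: 2 1-bromo-3,5-bis(triisopropylsilyloxy)benzene
Conditions: TIPSCl (2.4 equiv), imidazole (5 equiv), DMF, rt
Reagents that add atoms: triisopropylsilyl chloride (TIPSCl), CC(C)[Si](Cl)(C(C)C)C(C)C
Why: Imidazole-promoted O-silylation masks both phenols, and TIPS is chosen because aryl TIPS ethers should withstand Grignard and alkyllithium reagents and cold methoxide yet fall to fluoride at the end.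

Step 2
Reactants: 2 1-bromo-3,5-bis(triisopropylsilyloxy)benzene; 3 1,7-dibromoheptane
Product: 5 1-(7-bromoheptyl)-3,5-bis(triisopropylsilyloxy)benzene, via aryl Grignard reagent 4 (not isolated)
Conditions: Mg, THF, reflux; then added slowly to 3 (3 equiv), Li2CuCl4 (3 mol %), THF, 0 °C → rt
Reagents that add atoms: none
Why: Magnesium insertion followed by copper-catalysed Kumada-type sp2–sp3 cross-coupling should stop at monosubstitution, because the Grignard reagent is added to an excess of the symmetrical dibromide and the silyl ethers are inert.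

Step 3
Reactants: 5 1-(7-bromoheptyl)-3,5-bis(triisopropylsilyloxy)benzene
Product: 6 1-(7-iodoheptyl)-3,5-bis(triisopropylsilyloxy)benzene
Conditions: NaI (5 equiv), acetone, reflux
Reagents that add atoms: sodium iodide, [Na+].[I-]
Why: Finkelstein halide exchange (SN2), driven by precipitation of NaBr, supplies the primary iodide needed for clean lithium–iodine exchange.

Step 4
Reactants: 7 (R)-oct-1-yn-3-ol
Product: 8 (R)-3-(trimethylsilyloxy)oct-1-yne
Conditions: TMSCl (1.2 equiv), imidazole (2 equiv), CH2Cl2, 0 °C; distillation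
Reagents that add atoms: trimethylsilyl chloride (TMSCl), C[Si](C)(C)Cl
Why: O-silylation leaves the C–O bond and hence the R configuration of 7 untouched, and TMS is chosen because the methoxide of step 6 removes it without a separate operation.

Step 5
Reactants: 8 (R)-3-(trimethylsilyloxy)oct-1-yne
Product: 9 (R,E)-4,4,5,5-tetramethyl-2-[3-(trimethylsilyloxy)oct-1-en-1-yl]-1,3,2-dioxaborolane
Conditions: HBpin (1.1 equiv), Cp2ZrHCl (5 mol %), Et3N (10 mol %), neat, 60 °C; Kugelrohr distillation
Reagents that add atoms: pinacolborane (HBpin), B1OC(C)(C)C(C)(C)O1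
Why: In this zirconocene-hydride-catalysed hydroboration, syn hydrozirconation places the metal on the terminal carbon and exchange with HBpin should deliver only the E-1-alkenylboronate, with the stereocentre as a spectator.

Step 6
Reactants: 6 1-(7-iodoheptyl)-3,5-bis(triisopropylsilyloxy)benzene; 9 (R,E)-4,4,5,5-tetramethyl-2-[3-(trimethylsilyloxy)oct-1-en-1-yl]-1,3,2-dioxaborolane
Product: 14 (6R,7Z)-15-[3,5-bis(triisopropylsilyloxy)phenyl]pentadec-7-en-6-ol, via alkyllithium 10 (not isolated), via lithium boronate 11 (not isolated), via iodoboronic ester 12 (not isolated), via TMS ether 13 (not isolated)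
Conditions: 6 (1.1 equiv), t-BuLi (2.2 equiv), Et2O–pentane, −78 °C; 9, THF, −78 °C; I2 (1.2 equiv), THF, −78 °C; NaOMe (4 equiv), MeOH, −78 → 0 °C; aq. Na2S2O3, then aq. citric acid work-up
Reagents that add atoms: none
Why: Zweifel olefination: lithium–iodine exchange turns 6 into the primary alkyllithium 10, which adds to the vacant boron p orbital of 9 faster than to any silyl ether and gives the tetracoordinate boronate 11, so that C8 and C9, both nucleophilic carbons, sit on one boron atom. Iodine, the oxidant of this like-polarity union, attacks the electron-rich C7=C8 bond of 11, and C9 migrates from boron to C8 antiperiplanar to the developing C7–I bond (1,2-metallate rearrangement), which forms the C8–C9 bond and gives 12. Methoxide then coordinates boron and triggers antiperiplanar loss of boron and iodide, and the sequence of anti addition and anti elimination converts the E geometry of 9 stereospecifically into the Z geometry of 13 whichever alkene face iodine takes, so the transient centres C7 and C8 need only their relative configuration. No ring is closed and no lasting stereocentre is created, and C6 keeps the R configuration of 7 because none of its bonds is broken. The step needs migration of the heptyl carbon only, which is secured because the pinacolate oxygens are non-migrating ligands, and it needs discrimination among the silyl ethers, which is secured by sterics: methoxide in methanol strips the unhindered O–TMS group to free 14, while the bulky aryl O–TIPS groups should persist at or below 0 °C.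

Step 7
Reactants: 14 (6R,7Z)-15-[3,5-bis(triisopropylsilyloxy)phenyl]pentadec-7-en-6-ol
Product: 15 (6R,7Z)-15-[3,5-bis(triisopropylsilyloxy)phenyl]pentadec-7-en-6-yl acetate
Conditions: Ac2O (1.5 equiv), pyridine, DMAP (cat.), CH2Cl2, 0 °C → rt
Reagents that add atoms: acetic anhydride, CC(=O)OC(C)=O
Why: DMAP-catalysed O-acylation takes place at oxygen with retention at C6, and only the secondary alcohol can react because both phenols are still silylated.

Step 8
Reactants: 15 (6R,7Z)-15-[3,5-bis(triisopropylsilyloxy)phenyl]pentadec-7-en-6-yl acetate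
Product: 16 (6R,7Z)-15-(3,5-dihydroxyphenyl)pentadec-7-en-6-yl acetate (target)
Conditions: TBAF (2.2 equiv), AcOH (2.5 equiv), THF, 0 °C
Reagents that add atoms: none
Why: Fluoride-induced desilylation of aryl silyl ethers is fast because phenoxide is a good leaving group, and the acetic acid buffer keeps the medium non-basic so that the allylic acetate and the Z alkene should persist.

Compound list
1 | 5-bromobenzene-1,3-diol | Oc1cc(O)cc(Br)c1 | starting material
2 | 1-bromo-3,5-bis(triisopropylsilyloxy)benzene | Brc1cc(O[Si](C(C)C)(C(C)C)C(C)C)cc(O[Si](C(C)C)(C(C)C)C(C)C)c1 | intermediate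
3 | 1,7-dibromoheptane | BrCCCCCCCBr | starting material
4 | [3,5-bis(triisopropylsilyloxy)phenyl]magnesium bromide | Br[Mg]c1cc(O[Si](C(C)C)(C(C)C)C(C)C)cc(O[Si](C(C)C)(C(C)C)C(C)C)c1 | intermediate
5 | 1-(7-bromoheptyl)-3,5-bis(triisopropylsilyloxy)benzene | BrCCCCCCCc1cc(O[Si](C(C)C)(C(C)C)C(C)C)cc(O[Si](C(C)C)(C(C)C)C(C)C)c1 | intermediate
6 | 1-(7-iodoheptyl)-3,5-bis(triisopropylsilyloxy)benzene | ICCCCCCCc1cc(O[Si](C(C)C)(C(C)C)C(C)C)cc(O[Si](C(C)C)(C(C)C)C(C)C)c1 | intermediate
7 | (R)-oct-1-yn-3-ol | CCCCC[C@@H](O)C#C | starting material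
8 | (R)-3-(trimethylsilyloxy)oct-1-yne | CCCCC[C@@H](O[Si](C)(C)C)C#C | intermediate
9 | (R,E)-4,4,5,5-tetramethyl-2-[3-(trimethylsilyloxy)oct-1-en-1-yl]-1,3,2-dioxaborolane | CCCCC[C@@H](O[Si](C)(C)C)/C=C/B1OC(C)(C)C(C)(C)O1 | intermediate
10 | 7-[3,5-bis(triisopropylsilyloxy)phenyl]heptyllithium | [Li]CCCCCCCc1cc(O[Si](C(C)C)(C(C)C)C(C)C)cc(O[Si](C(C)C)(C(C)C)C(C)C)c1 | intermediate
11 | lithium pinacolato(arylheptyl)[(R,E)-3-(trimethylsilyloxy)oct-1-enyl]borate | [Li+].CCCCC[C@@H](O[Si](C)(C)C)/C=C/[B-]1(CCCCCCCc2cc(O[Si](C(C)C)(C(C)C)C(C)C)cc(O[Si](C(C)C)(C(C)C)C(C)C)c2)OC(C)(C)C(C)(C)O1 | intermediate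
12 | pinacol 15-[3,5-bis(triisopropylsilyloxy)phenyl]-7-iodo-6-(trimethylsilyloxy)pentadecan-8-ylboronate, anti adduct, drawn as the 6R,7R,8S isomer (the 6R,7S,8R isomer from the other alkene face leads to the same alkene) | CCCCC[C@@H](O[Si](C)(C)C)[C@H](I)[C@H](CCCCCCCc1cc(O[Si](C(C)C)(C(C)C)C(C)C)cc(O[Si](C(C)C)(C(C)C)C(C)C)c1)B1OC(C)(C)C(C)(C)O1 | intermediate
13 | (6R,7Z)-15-[3,5-bis(triisopropylsilyloxy)phenyl]-6-(trimethylsilyloxy)pentadec-7-ene | CCCCC[C@H](/C=C\CCCCCCCc1cc(O[Si](C(C)C)(C(C)C)C(C)C)cc(O[Si](C(C)C)(C(C)C)C(C)C)c1)O[Si](C)(C)C | intermediate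
14 | (6R,7Z)-15-[3,5-bis(triisopropylsilyloxy)phenyl]pentadec-7-en-6-ol | CCCCC[C@H](/C=C\CCCCCCCc1cc(O[Si](C(C)C)(C(C)C)C(C)C)cc(O[Si](C(C)C)(C(C)C)C(C)C)c1)O | intermediate
15 | (6R,7Z)-15-[3,5-bis(triisopropylsilyloxy)phenyl]pentadec-7-en-6-yl acetate | CCCCC[C@H](/C=C\CCCCCCCc1cc(O[Si](C(C)C)(C(C)C)C(C)C)cc(O[Si](C(C)C)(C(C)C)C(C)C)c1)OC(C)=O | intermediate
16 | (6R,7Z)-15-(3,5-dihydroxyphenyl)pentadec-7-en-6-yl acetate | CCCCC[C@H](/C=C\CCCCCCCc1cc(O)cc(O)c1)OC(C)=O | target

Total step count: 8
Longest linear sequence: 6 (steps 1, 2, 3, 6, 7, 8). The second branch (steps 4 and 5) joins at step 6.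

Steps most likely to fail

Step 6. Several processes may go wrong:
- The alkyllithium may be quenched or undergo Wurtz-type self-coupling before it reaches boron.
- The electron-rich ring may be iodinated, or methoxide may remove the aryl silyl groups, once base and excess iodine are present together.
- The cis geometry may erode through competing syn elimination.

The fallback sets out from 7 and 6 and comes back at 14. It makes the same C8–C9 bond by SN2 alkylation and sets the geometry afterwards. Compound 7 is doubly deprotonated with n-BuLi (2.1 equiv) in THF–DMPU to the O,C-dilithio derivative of (R)-oct-1-yn-3-ol F1. Its acetylide carbon is alkylated by 6 to give (R)-15-[3,5-bis(triisopropylsilyloxy)phenyl]pentadec-7-yn-6-ol F2. Lindlar semihydrogenation (H2, Pd/CaCO3–Pb, quinoline) then gives 14 by syn delivery of hydrogen.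

Step 2. Several processes may go wrong:
- Magnesium insertion into the hindered, electron-rich bromide may be sluggish.
- The Grignard reagent may homocouple.
- A second substitution of the dibromide may occur.
- Removal of the excess dibromide may be laborious.

The fallback sets out from 2 and comes back at 6, bypassing 5. Sonogashira coupling of 2 with commercial hept-6-yn-1-ol (Pd(PPh3)4, CuI, Et3N, 70 °C) gives 7-[3,5-bis(triisopropylsilyloxy)phenyl]hept-6-yn-1-ol F3. Full hydrogenation (H2, Pd/C, EtOAc) gives 7-[3,5-bis(triisopropylsilyloxy)phenyl]heptan-1-ol F4. Appel iodination (I2, PPh3, imidazole, CH2Cl2) then gives 6.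

Step 5. The labile TMS ether may be lost under the warm hydroboration conditions or on isolation, and the alkyne may be hydroborated twice.

The fallback sets out from 7 and comes back at 9, with the order of events reversed so that the TMS group is put on last. Unprotected 7 is treated with HBpin (2.2 equiv) and the same zirconium catalyst. The hydroxyl is masked in the flask as its borate, which gives pinacol (R,E)-[3-(pinacolboryloxy)oct-1-en-1-yl]boronate F5. Aqueous work-up cleaves the O–B bond and gives the robust, chromatographable (R,E)-1-(4,4,5,5-tetramethyl-1,3,2-dioxaborolan-2-yl)oct-1-en-3-ol F6. Silylation with TMSCl and imidazole gives 9, which is filtered, concentrated and used directly in step 6.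

Further compounds
F1 | step 6 | O,C-dilithio derivative of (R)-oct-1-yn-3-ol | CCCCC[C@@H](O[Li])C#C[Li]
F2 | step 6 | (R)-15-[3,5-bis(triisopropylsilyloxy)phenyl]pentadec-7-yn-6-ol | CCCCC[C@@H](O)C#CCCCCCCCc1cc(O[Si](C(C)C)(C(C)C)C(C)C)cc(O[Si](C(C)C)(C(C)C)C(C)C)c1
F3 | step 2 | 7-[3,5-bis(triisopropylsilyloxy)phenyl]hept-6-yn-1-ol | OCCCCCC#Cc1cc(O[Si](C(C)C)(C(C)C)C(C)C)cc(O[Si](C(C)C)(C(C)C)C(C)C)c1
F4 | step 2 | 7-[3,5-bis(triisopropylsilyloxy)phenyl]heptan-1-ol | OCCCCCCCc1cc(O[Si](C(C)C)(C(C)C)C(C)C)cc(O[Si](C(C)C)(C(C)C)C(C)C)c1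
F5 | step 5 | pinacol (R,E)-[3-(pinacolboryloxy)oct-1-en-1-yl]boronate | CCCCC[C@@H](OB1OC(C)(C)C(C)(C)O1)/C=C/B1OC(C)(C)C(C)(C)O1
F6 | step 5 | (R,E)-1-(4,4,5,5-tetramethyl-1,3,2-dioxaborolan-2-yl)oct-1-en-3-ol | CCCCC[C@@H](O)/C=C/B1OC(C)(C)C(C)(C)O1
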